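**Plan**

1. Retrosynthesis: the last cut is the 5-O-methyl ether (a symmetry helper). Ring C is then cut in one stroke at O1–C2 and C4–C4a, leading back to an aryl ester in which O1 is tied to C4 by a temporary ester bond that the target does not contain.
2. The ester is cut into the mirror-symmetric 3,5-dimethoxy-4-prenylphenol (ring A) and a (2R,3S)-3-arylglycidic acid (C2, C3, C4 and ring B).
3. Forward: ring A by lithiation and prenylation between the two methoxy groups; the glycidate by Darzens condensation and lipase resolution; esterification; then a photo-Fries shift of the acyl group from O1 to C4a, followed in the same flask by acid-induced opening of the epoxide at C2 by the freed O1–H, which closes ring C; MgI2 finally frees 5-OH.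
4. Enabling features: in ring A, C6 (prenyl) is para to O1 and, while O5 and O7 are both methylated, C4a and C8 are equivalent, so the acyl group can reach only one kind of carbon. C2 is benzylic and para to the 4'-methoxy group of ring B, so the epoxide opens there.
5. Stereochemistry: C3 (R) comes from the resolved epoxide and is retained; C2 (R) arises by inversion at the benzylic epoxide carbon, giving the 2,3-trans isomer.

Key step: step 9

Remark: 3,5-dimethoxyphenol, prenyl bromide, isovanillin and methyl chloroacetate are taken as commercial; the racemic glycidic ester is written as the 1:1 pair of the SMILES of both trans enantiomers.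

**Route**

Step 1
Reactants: 1 3,5-dimethoxyphenol
Product: 2 (3,5-dimethoxyphenoxy)tri(propan-2-yl)silane
Conditions: i-Pr3SiCl, imidazole, DMF, rt
Reagents that add atoms: chlorotri(propan-2-yl)silane, CC(C)[Si](Cl)(C(C)C)C(C)C
Why: Silyl ether protection of the phenol should give a bulky, weakly coordinating ether that withstands n-BuLi and shields both positions next to it.

Step 2
Reactants: 2 (3,5-dimethoxyphenoxy)tri(propan-2-yl)silane; 3 1-bromo-3-methylbut-2-ene (prenyl bromide)
Product: 5 [3,5-dimethoxy-4-(3-methylbut-2-en-1-yl)phenoxy]tri(propan-2-yl)silane, via aryllithium 4 (not isolated)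
Conditions: n-BuLi, TMEDA, THF, 0 °C → rt; then CuBr·SMe2 (10 mol %), 3, −78 °C → rt
Reagents that add atoms: none
Why: Directed ortho-metalation should occur at the carbon between the two methoxy groups (cooperative directors, while the carbons next to the bulky silyl ether are shielded), and the aryllithium should be alkylated at the primary carbon of prenyl bromide (copper-catalysed allylic substitution), which places the prenyl group para to the future O1.

Step 3
Reactants: 5 [3,5-dimethoxy-4-(3-methylbut-2-en-1-yl)phenoxy]tri(propan-2-yl)silane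
Product: 6 3,5-dimethoxy-4-(3-methylbut-2-en-1-yl)phenol
Conditions: Bu4NF, AcOH, THF, 0 °C → rt
Reagents that add atoms: none
Why: Fluoride-induced desilylation of an aryl silyl ether, buffered with AcOH, should free the phenol without touching the prenyl alkene.

Step 4
Reactants: 7 3-hydroxy-4-methoxybenzaldehyde (isovanillin)
Product: 8 4-methoxy-3-(methoxymethoxy)benzaldehyde
Conditions: MOMCl, i-Pr2NEt, CH2Cl2, 0 °C → rt
Reagents that add atoms: chloromethyl methyl ether, COCCl
Why: O-Alkylation of the phenol gives a MOM acetal that withstands methoxide, hydroxide, the lipase and UV light and is removed by the acid used in the key step.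

Step 5
Reactants: 8 4-methoxy-3-(methoxymethoxy)benzaldehyde; 9 methyl chloroacetate
Product: 10 racemic methyl trans-3-[4-methoxy-3-(methoxymethoxy)phenyl]oxirane-2-carboxylate
Conditions: NaOMe, MeOH, −10 °C → rt
Reagents that add atoms: none
Why: The Darzens glycidic ester condensation of an electron-rich aromatic aldehyde should give mainly the trans-epoxide, here as the racemate, because the aldolate leading to it closes fastest while the other reverts.

Step 6
Reactants: 10 racemic methyl trans-3-[4-methoxy-3-(methoxymethoxy)phenyl]oxirane-2-carboxylate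
Product: 11 methyl (2R,3S)-3-[4-methoxy-3-(methoxymethoxy)phenyl]oxirane-2-carboxylate
Conditions: Serratia marcescens lipase, toluene/aq. phosphate buffer (pH 8), 30 °C, to slightly beyond half conversion
Reagents that add atoms: none
Why: Lipase-catalysed kinetic resolution by enantioselective ester hydrolysis, established for the trans-3-(4-methoxyphenyl)glycidic methyl ester, should consume the (2S,3R)-ester (its acid decarboxylates to the arylacetaldehyde) and leave the (2R,3S)-ester, which fixes the configuration of the future C3.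

Step 7
Reactants: 11 methyl (2R,3S)-3-[4-methoxy-3-(methoxymethoxy)phenyl]oxirane-2-carboxylate
Product: 12 potassium (2R,3S)-3-[4-methoxy-3-(methoxymethoxy)phenyl]oxirane-2-carboxylate
Conditions: KOH (1.0 equiv), MeOH, 0 °C; precipitation with Et2O
Reagents that add atoms: potassium hydroxide, [K+].[OH-]
Why: Saponification with one equivalent of hydroxide gives the glycidate salt, which is kept as the salt because the free 3-arylglycidic acid decarboxylates, and no stereocenter is touched.

Step 8
Reactants: 12 potassium (2R,3S)-3-[4-methoxy-3-(methoxymethoxy)phenyl]oxirane-2-carboxylate; 6 3,5-dimethoxy-4-(3-methylbut-2-en-1-yl)phenol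
Product: 13 3,5-dimethoxy-4-(3-methylbut-2-en-1-yl)phenyl (2R,3S)-3-[4-methoxy-3-(methoxymethoxy)phenyl]oxirane-2-carboxylate
Conditions: EDC·HCl, DMAP (cat.), CH2Cl2/DMF, 0 °C → rt
Reagents that add atoms: none
Why: Carbodiimide/DMAP (Steglich) esterification of the carboxylate with the unhindered, electron-rich phenol should build the temporary O–acyl bond under nearly neutral conditions that spare the epoxide, the MOM acetal and the prenyl group.

Step 9
Reactants: 13 3,5-dimethoxy-4-(3-methylbut-2-en-1-yl)phenyl (2R,3S)-3-[4-methoxy-3-(methoxymethoxy)phenyl]oxirane-2-carboxylate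
Product: 16 (2R,3R)-3-hydroxy-2-(3-hydroxy-4-methoxyphenyl)-5,7-dimethoxy-6-(3-methylbut-2-en-1-yl)-2,3-dihydro-4H-chromen-4-one, via epoxy ketone 14 (not isolated), via MOM-protected dihydroflavonol 15 (not isolated)
Conditions: hν (254 nm, quartz), degassed MeCN (0.005 M), rt; then 3 M aq. HCl/MeOH, 40 °C
Reagents that add atoms: none
Why: Proposed new method: light excites the aryl ester, the ArO–C(=O) bond breaks homolytically to an aryloxyl/acyl radical pair held in the solvent cage, the pair recombines at an ortho carbon and tautomerisation gives the 2-hydroxyaryl epoxy ketone 14 (C4–C4a bond), after which the added acid activates the epoxide for attack of the freed phenolic OH on the benzylic carbon (O1–C2 bond) and finally methanolyses the MOM acetal. The closest known reaction types are the photo-Fries rearrangement of aryl cinnamates to 2'-hydroxychalcones and the acid-induced cyclisation of 2'-hydroxychalcone epoxides to trans-dihydroflavonols, and what is new is an epoxy acyl group as the migrating unit and the coupling of the two events in one flask. Ring C closes by 6-endo-tet opening of the epoxide at the benzylic carbon and not by 5-exo-tet attack at the carbon next to the carbonyl, because the 4-methoxy group of ring B stands para to the benzylic carbon and stabilises positive charge there. C3 keeps the R configuration of the resolved epoxide, and C2 is set by inversion at the (S)-configured benzylic epoxide carbon, which gives the 2,3-trans (2R,3R) product, the more stable diequatorial isomer also if the opening gains cation character. The step needs migration to a single ring carbon and a single cyclisation mode, which the substrate secures because the para position carries the prenyl group, the two ortho carbons are equivalent by the mirror symmetry of the 3,5-dimethoxy-4-prenylphenoxy group and only one phenolic OH is free. It also needs the epoxide to stay unactivated until the acyl group has moved, since acid acting on the ester would alkylate the ortho carbon and give a 4-aryl-dihydrocoumarin, hence the neutral photochemical trigger with acid added only afterwards; the oxiranyl acyl radical should resist decarbonylation because that would give a strained σ-radical.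

Step 10
Reactants: 16 (2R,3R)-3-hydroxy-2-(3-hydroxy-4-methoxyphenyl)-5,7-dimethoxy-6-(3-methylbut-2-en-1-yl)-2,3-dihydro-4H-chromen-4-one
Product: 17 (2R,3R)-3,5-dihydroxy-2-(3-hydroxy-4-methoxyphenyl)-7-methoxy-6-(3-methylbut-2-en-1-yl)-2,3-dihydro-4H-chromen-4-one
Conditions: MgI2·OEt2 (3 equiv), THF, 60 °C; then H2O
Reagents that add atoms: none
Why: Chelation-controlled ether cleavage, known for 5-methoxy prenylflavanones, should let magnesium bound between C4=O and the peri 5-methoxy oxygen deliver iodide to that methyl group only, leaving the 7- and 4'-methyl ethers, the prenyl group and both stereocenters untouched.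

**Compound list**

1 | 3,5-dimethoxyphenol | COc1cc(O)cc(OC)c1 | starting material
2 | (3,5-dimethoxyphenoxy)tri(propan-2-yl)silane | COc1cc(OC)cc(O[Si](C(C)C)(C(C)C)C(C)C)c1 | intermediate
3 | 1-bromo-3-methylbut-2-ene (prenyl bromide) | CC(C)=CCBr | starting material
4 | [2,6-dimethoxy-4-(triisopropylsilyloxy)phenyl]lithium | [Li]c1c(OC)cc(O[Si](C(C)C)(C(C)C)C(C)C)cc1OC | intermediate
5 | [3,5-dimethoxy-4-(3-methylbut-2-en-1-yl)phenoxy]tri(propan-2-yl)silane | COc1cc(O[Si](C(C)C)(C(C)C)C(C)C)cc(OC)c1CC=C(C)C | intermediate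
6 | 3,5-dimethoxy-4-(3-methylbut-2-en-1-yl)phenol | COc1cc(O)cc(OC)c1CC=C(C)C | intermediate
7 | 3-hydroxy-4-methoxybenzaldehyde (isovanillin) | COc1ccc(C=O)cc1O | starting material
8 | 4-methoxy-3-(methoxymethoxy)benzaldehyde | COCOc1cc(C=O)ccc1OC | intermediate
9 | methyl chloroacetate | COC(=O)CCl | starting material
10 | racemic methyl trans-3-[4-methoxy-3-(methoxymethoxy)phenyl]oxirane-2-carboxylate (1:1 pair of the 2R,3S and 2S,3R esters) | COC(=O)[C@@H]1O[C@H]1c1ccc(OC)c(OCOC)c1.COC(=O)[C@H]1O[C@@H]1c1ccc(OC)c(OCOC)c1 | intermediate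
11 | methyl (2R,3S)-3-[4-methoxy-3-(methoxymethoxy)phenyl]oxirane-2-carboxylate | COC(=O)[C@@H]1O[C@H]1c1ccc(OC)c(OCOC)c1 | intermediate
12 | potassium (2R,3S)-3-[4-methoxy-3-(methoxymethoxy)phenyl]oxirane-2-carboxylate | [K+].[O-]C(=O)[C@@H]1O[C@H]1c1ccc(OC)c(OCOC)c1 | intermediate
13 | 3,5-dimethoxy-4-(3-methylbut-2-en-1-yl)phenyl (2R,3S)-3-[4-methoxy-3-(methoxymethoxy)phenyl]oxirane-2-carboxylate | COc1cc(OC(=O)[C@@H]2O[C@H]2c2ccc(OC)c(OCOC)c2)cc(OC)c1CC=C(C)C | intermediate
14 | [6-hydroxy-2,4-dimethoxy-3-(3-methylbut-2-en-1-yl)phenyl]{(2R,3S)-3-[4-methoxy-3-(methoxymethoxy)phenyl]oxiran-2-yl}methanone | COc1cc(O)c(C(=O)[C@@H]2O[C@H]2c2ccc(OC)c(OCOC)c2)c(OC)c1CC=C(C)C | intermediate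
15 | (2R,3R)-3-hydroxy-5,7-dimethoxy-2-[4-methoxy-3-(methoxymethoxy)phenyl]-6-(3-methylbut-2-en-1-yl)-2,3-dihydro-4H-chromen-4-one | COCOc1cc([C@H]2Oc3cc(OC)c(CC=C(C)C)c(OC)c3C(=O)[C@@H]2O)ccc1OC | intermediate
16 | (2R,3R)-3-hydroxy-2-(3-hydroxy-4-methoxyphenyl)-5,7-dimethoxy-6-(3-methylbut-2-en-1-yl)-2,3-dihydro-4H-chromen-4-one | COc1ccc([C@H]2Oc3cc(OC)c(CC=C(C)C)c(OC)c3C(=O)[C@@H]2O)cc1O | intermediate
17 | (2R,3R)-3,5-dihydroxy-2-(3-hydroxy-4-methoxyphenyl)-7-methoxy-6-(3-methylbut-2-en-1-yl)-2,3-dihydro-4H-chromen-4-one | COc1ccc([C@H]2Oc3cc(OC)c(CC=C(C)C)c(O)c3C(=O)[C@@H]2O)cc1O | target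

**Summary**

Total step count: 10. Longest linear sequence: 7 steps (steps 4, 5, 6, 7, 8, 9, 10).

**Steps most likely to fail**

Step 9 (Proposed new method). What may go wrong: escape of the radical pair from the solvent cage, which returns phenol 6 and fragments of the acyl radical; competing light-induced cleavage of the aryl oxirane; and opening of the epoxide at the carbon next to the carbonyl or by methanol instead of by the phenol. The fallback uses known chemistry, sets out from 6 and 8 and comes back at 16. Phenol 6 would be protected (MOMCl, i-Pr2NEt) as 1,3-dimethoxy-5-(methoxymethoxy)-2-(3-methylbut-2-en-1-yl)benzene F1. Ortho-lithiation next to the MOM ether (n-BuLi, THF, 0 °C) would give [2,4-dimethoxy-6-(methoxymethoxy)-3-(3-methylbut-2-en-1-yl)phenyl]lithium F2, which would be acetylated with N-methoxy-N-methylacetamide to 1-[2,4-dimethoxy-6-(methoxymethoxy)-3-(3-methylbut-2-en-1-yl)phenyl]ethan-1-one F3. Claisen–Schmidt condensation with 8 (KOH, EtOH) would give (E)-1-[2,4-dimethoxy-6-(methoxymethoxy)-3-(3-methylbut-2-en-1-yl)phenyl]-3-[4-methoxy-3-(methoxymethoxy)phenyl]prop-2-en-1-one F4. Juliá–Colonna epoxidation (poly-L-leucine, urea–H2O2, DBU, THF) is a nucleophilic oxidation that should spare the prenyl alkene; it is expected to give the αR,βS epoxide [2,4-dimethoxy-6-(methoxymethoxy)-3-(3-methylbut-2-en-1-yl)phenyl]{(2R,3S)-3-[4-methoxy-3-(methoxymethoxy)phenyl]oxiran-2-yl}methanone F5. Finally 3 M HCl/MeOH at 45 °C should remove both MOM groups and close ring C through 14 and 15 to 16.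

Step 6. What may go wrong: insufficient discrimination of the two enantiomers by the lipase on a substrate that carries an extra 3-alkoxy group, so that the recovered ester is of low enantiomeric purity or little of it is recovered. The fallback sets out from 8 and comes back at 11. Horner–Wadsworth–Emmons olefination of 8 (trimethyl phosphonoacetate, NaH, THF) would give methyl (E)-3-[4-methoxy-3-(methoxymethoxy)phenyl]prop-2-enoate F6. Shi epoxidation would then give 11, using the enantiomer of the fructose-derived 4,5-di-O-acetyl ketone catalyst that delivers the (2R,3S) series (the ketone from L-fructose is expected), KHSO5 (as 2KHSO5·KHSO4·K2SO4), NaHCO3, MeCN/H2O, 0 °C.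

Step 10. What may go wrong: loss of site selectivity in the ether cleavage, addition of HI to the prenyl alkene or ring closure of the new 5-OH onto it, and epimerisation through reversible opening of ring C at C2. The fallback completes the prenyl group only after the demethylation; it sets out from 2 and comes back at 17. Compound 2 would be lithiated as in step 2 (through 4) and quenched with allyl bromide to give [3,5-dimethoxy-4-(prop-2-en-1-yl)phenoxy]tri(propan-2-yl)silane F7. Desilylation (Bu4NF, AcOH) would give 3,5-dimethoxy-4-(prop-2-en-1-yl)phenol F8. Esterification with 12 as in step 8 would give 3,5-dimethoxy-4-(prop-2-en-1-yl)phenyl (2R,3S)-3-[4-methoxy-3-(methoxymethoxy)phenyl]oxirane-2-carboxylate F9. The conditions of step 9 would lead through [6-hydroxy-2,4-dimethoxy-3-(prop-2-en-1-yl)phenyl]{(2R,3S)-3-[4-methoxy-3-(methoxymethoxy)phenyl]oxiran-2-yl}methanone F10 and (2R,3R)-3-hydroxy-5,7-dimethoxy-2-[4-methoxy-3-(methoxymethoxy)phenyl]-6-(prop-2-en-1-yl)-2,3-dihydro-4H-chromen-4-one F11, neither isolated, to (2R,3R)-3-hydroxy-2-(3-hydroxy-4-methoxyphenyl)-5,7-dimethoxy-6-(prop-2-en-1-yl)-2,3-dihydro-4H-chromen-4-one F12. An allyl group cannot form a tertiary cation, so a stronger chelating Lewis acid (BCl3, CH2Cl2, −78 → 0 °C) could cleave the 5-O-methyl group to give (2R,3R)-3,5-dihydroxy-2-(3-hydroxy-4-methoxyphenyl)-7-methoxy-6-(prop-2-en-1-yl)-2,3-dihydro-4H-chromen-4-one F13. Cross-metathesis with 2-methyl-2-butene (second-generation Grubbs catalyst, CH2Cl2, 40 °C) would then turn allyl into prenyl and give 17.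

Further compounds
F1 | step 9 | 1,3-dimethoxy-5-(methoxymethoxy)-2-(3-methylbut-2-en-1-yl)benzene | COCOc1cc(OC)c(CC=C(C)C)c(OC)c1
F2 | step 9 | [2,4-dimethoxy-6-(methoxymethoxy)-3-(3-methylbut-2-en-1-yl)phenyl]lithium | [Li]c1c(OCOC)cc(OC)c(CC=C(C)C)c1OC
F3 | step 9 | 1-[2,4-dimethoxy-6-(methoxymethoxy)-3-(3-methylbut-2-en-1-yl)phenyl]ethan-1-one | CC(=O)c1c(OCOC)cc(OC)c(CC=C(C)C)c1OC
F4 | step 9 | (E)-1-[2,4-dimethoxy-6-(methoxymethoxy)-3-(3-methylbut-2-en-1-yl)phenyl]-3-[4-methoxy-3-(methoxymethoxy)phenyl]prop-2-en-1-one | COCOc1cc(OC)c(CC=C(C)C)c(OC)c1C(=O)/C=C/c1ccc(OC)c(OCOC)c1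
F5 | step 9 | [2,4-dimethoxy-6-(methoxymethoxy)-3-(3-methylbut-2-en-1-yl)phenyl]{(2R,3S)-3-[4-methoxy-3-(methoxymethoxy)phenyl]oxiran-2-yl}methanone | COCOc1cc(OC)c(CC=C(C)C)c(OC)c1C(=O)[C@@H]1O[C@H]1c1ccc(OC)c(OCOC)c1
F6 | step 6 | methyl (E)-3-[4-methoxy-3-(methoxymethoxy)phenyl]prop-2-enoate | COC(=O)/C=C/c1ccc(OC)c(OCOC)c1
F7 | step 10 | [3,5-dimethoxy-4-(prop-2-en-1-yl)phenoxy]tri(propan-2-yl)silane | C=CCc1c(OC)cc(O[Si](C(C)C)(C(C)C)C(C)C)cc1OC
F8 | step 10 | 3,5-dimethoxy-4-(prop-2-en-1-yl)phenol | C=CCc1c(OC)cc(O)cc1OC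
F9 | step 10 | 3,5-dimethoxy-4-(prop-2-en-1-yl)phenyl (2R,3S)-3-[4-methoxy-3-(methoxymethoxy)phenyl]oxirane-2-carboxylate | C=CCc1c(OC)cc(OC(=O)[C@@H]2O[C@H]2c2ccc(OC)c(OCOC)c2)cc1OC
F10 | step 10 | [6-hydroxy-2,4-dimethoxy-3-(prop-2-en-1-yl)phenyl]{(2R,3S)-3-[4-methoxy-3-(methoxymethoxy)phenyl]oxiran-2-yl}methanone | C=CCc1c(OC)cc(O)c(C(=O)[C@@H]2O[C@H]2c2ccc(OC)c(OCOC)c2)c1OC
F11 | step 10 | (2R,3R)-3-hydroxy-5,7-dimethoxy-2-[4-methoxy-3-(methoxymethoxy)phenyl]-6-(prop-2-en-1-yl)-2,3-dihydro-4H-chromen-4-one | COCOc1cc([C@H]2Oc3cc(OC)c(CC=C)c(OC)c3C(=O)[C@@H]2O)ccc1OC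
F12 | step 10 | (2R,3R)-3-hydroxy-2-(3-hydroxy-4-methoxyphenyl)-5,7-dimethoxy-6-(prop-2-en-1-yl)-2,3-dihydro-4H-chromen-4-one | COc1ccc([C@H]2Oc3cc(OC)c(CC=C)c(OC)c3C(=O)[C@@H]2O)cc1O
F13 | step 10 | (2R,3R)-3,5-dihydroxy-2-(3-hydroxy-4-methoxyphenyl)-7-methoxy-6-(prop-2-en-1-yl)-2,3-dihydro-4H-chromen-4-one | COc1ccc([C@H]2Oc3cc(OC)c(CC=C)c(O)c3C(=O)[C@@H]2O)cc1O
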